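**Plan**
- Retrosynthetic cuts: the C15–O ester bond (oleoyl chloride + isocupressic acid); then C13–C16 and C14–C15 across a C13≡C14 alkyne (alkyne + Me3Al + CH2O); then C12–C13 (tosylate + acetylide); then back to a podocarpane whose ring C is opened at C12–C13 and C13–C14 with loss of C13.
- Enabling feature: the terminus C13(C16)=C14–C15–O is an (E)-3-methylalk-2-en-1-ol, the pattern left by methyl–metal syn-addition to a terminal alkyne followed by one-carbon capture. Rings A/B (C1–C10, axial C19 acid on C4) are those of podocarpic acid, whose ring-C carbons C14, C11 and C12 become C17, C11 and C12.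
- Forward order: no ring is built. Ring C is reduced, desaturated and ozonised to a 13-oxa lactone, which selenolate unzips to the 8(17)-ene and the C11–C12 arm; the chain then grows by C13≡C14 (acetylide), C16 and C15 (key step), and is capped with the oleoyl group.
- Stereochemistry: C4, C5 and C10 come from podocarpic acid; C9 is set in step 3 by axial protonation trans to C20; 13E follows from syn-carbometalation with retention on trapping; the oleoyl Z-alkene is bought with oleic acid.
- The C19 acid is carried unprotected; its axial hindrance is what distinguishes it from every other carboxyl group met on the way.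

Key step: step 12

Assumption: the target is taken as the 15-O-oleoyl ester of natural isocupressic acid, (4S,5R,9S,10R,13E) with a (9Z)-octadec-9-enoyl group.
Remarks: podocarpane numbering is used for 1–8 and 11, labdane numbering for 9, 10 and from 12 on (podocarpane C14 = labdane C17; C13 is excised). C8 (8β-H in 5–14) is a temporary centre erased in step 8. Paraformaldehyde 21 is entered by its monomer unit.

**Route**

Step 1
Reactants: 1 podocarpic acid
Product: 2 O-methylpodocarpic acid
Conditions: Me2SO4, NaOH, H2O, 0 °C → rt; then HCl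
Reagents that add atoms: dimethyl sulfate, COS(=O)(=O)OC
Why: Williamson ether synthesis, in which the phenoxide is methylated in aqueous alkali far faster than the axial, neopentyl-type C19 carboxylate, so the acid should stay free.

Step 2
Reactants: 2 O-methylpodocarpic acid
Product: 5 12-oxopodocarp-9(11)-en-19-oic acid, via Birch dienol ether 3 (not isolated), via deconjugated enone 4 (not isolated)
Conditions: Li, NH3(l), THF, t-BuOH, −78 → −33 °C; MeOH; then 3 M HCl, MeOH, 60 °C
Reagents that add atoms: water, O
Why: Birch reduction protonates C11 and C14 and leaves the enol ether C12=C13 and the tetrasubstituted C8=C9 alkene (the carboxylate is inert to lithium in ammonia), and acid then hydrolyses the enol ether and moves the alkene into conjugation, C8 being expected to take the more stable 8β-H configuration under these equilibrating conditions.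

Step 3
Reactants: 5 12-oxopodocarp-9(11)-en-19-oic acid
Product: 6 12-oxopodocarpan-19-oic acid (8β,9α)
Conditions: Li, NH3(l), THF, t-BuOH (1 equiv), −78 °C; solid NH4Cl
Reagents that add atoms: none
Why: Dissolving-metal conjugate reduction of the enone, in which the C9 carbanion is protonated axially on the α face, trans to the C20 methyl on C10 (as with steroidal 9(11)-en-12-ones), which sets the C9 centre of the target (9S) and gives the trans–anti–trans ketone.

Step 4
Reactants: 6 12-oxopodocarpan-19-oic acid (8β,9α)
Product: 8 12-oxopodocarp-13-en-19-oic acid, via bis-silyl enol ether 7 (not isolated)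
Conditions: LDA (2.5 equiv), TMSCl, THF, −78 °C; solvent exchange; Pd(OAc)2, MeCN, rt; aq. NH4Cl
Reagents that add atoms: none
Why: Saegusa–Ito oxidation, in which LDA deprotonates the open C13 methylene rather than C11 (flanked by C9 and screened by C1 and the C20 methyl) and Pd(II) dehydrosilylates the Δ12 silyl enol ether, the transient silyl ester being lost on work-up.

Step 5
Reactants: 8 12-oxopodocarp-13-en-19-oic acid
Product: 11 12-oxo-13-oxapodocarpan-19-oic acid (δ-lactone), via seco aldehyde acid 9 (not isolated), via seco hydroxy acid 10 (not isolated)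
Conditions: O3, CH2Cl2–MeOH, −78 °C; then NaBH4, aq. NaOH, 0 °C → rt; then 2 M HCl, rt
Reagents that add atoms: ozone, O=[O+][O-]
Why: Ozonolysis of a conjugated enone takes the abnormal course in which the α-carbon C13 leaves as formic acid, so C12 emerges as a carboxyl group and C14 as an aldehyde (the cleavage known for steroidal 1-en-3-ones), after which borohydride reduces only the aldehyde and acid closes the six-membered lactone.

Step 6
Reactants: 11 12-oxo-13-oxapodocarpan-19-oic acid (δ-lactone)
Product: 12 17-(phenylselanyl)-13,14,15,16-tetranorlabdane-12,19-dioic acid (8β-H)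
Conditions: (PhSe)2, NaBH4, DMF, rt; then 11, 120 °C; aq. HCl
Reagents that add atoms: diphenyl diselenide, c1ccc(cc1)[Se][Se]c1ccccc1
Why: SN2 O-alkyl cleavage of a lactone by the soft, weakly basic benzeneselenolate at the primary O–CH2 carbon (C14, now C17), with the C12 carboxylate as leaving group and the C19 carboxylate as a spectator.

Step 7
Reactants: 12 17-(phenylselanyl)-13,14,15,16-tetranorlabdane-12,19-dioic acid (8β-H)
Product: 13 12-methyl hydrogen 17-(phenylselanyl)-13,14,15,16-tetranorlabdane-12,19-dioate
Conditions: MeOH, H2SO4 (cat.), reflux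
Reagents that add atoms: methanol, CO
Why: Fischer esterification responds strongly to steric hindrance, so the primary C12 acid should be esterified while the axial tertiary C19 acid, 1,3-diaxial to C20, is left untouched.

Step 8
Reactants: 13 12-methyl hydrogen 17-(phenylselanyl)-13,14,15,16-tetranorlabdane-12,19-dioate
Product: 15 12-methyl hydrogen 13,14,15,16-tetranorlabd-8(17)-ene-12,19-dioate, via selenoxide 14 (not isolated)
Conditions: mCPBA (1.05 equiv), CH2Cl2, −78 °C; then i-Pr2NH, −78 → 40 °C
Reagents that add atoms: none
Why: Selenide oxidation and selenoxide syn-elimination, in which C8–H is the only β-hydrogen so the 8(17)-exocyclic alkene is the only possible regioisomer, and the one equivalent of peracid is consumed before any alkene exists.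

Step 9
Reactants: 15 12-methyl hydrogen 13,14,15,16-tetranorlabd-8(17)-ene-12,19-dioate
Product: 16 12-hydroxy-13,14,15,16-tetranorlabd-8(17)-en-19-oic acid
Conditions: DIBAL-H (4 equiv), CH2Cl2, −78 → 0 °C; Rochelle salt
Reagents that add atoms: none
Why: Hydride reduction of an ester to the primary alcohol, in which the C19 acid is converted at once into a hindered aluminium carboxylate that should not be reduced at or below 0 °C and the isolated alkene is inert.

Step 10
Reactants: 16 12-hydroxy-13,14,15,16-tetranorlabd-8(17)-en-19-oic acid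
Product: 17 12-(p-tolylsulfonyloxy)-13,14,15,16-tetranorlabd-8(17)-en-19-oic acid
Conditions: TsCl, pyridine, CH2Cl2, 0 °C; then H2O, rt
Reagents that add atoms: p-toluenesulfonyl chloride, Cc1ccc(cc1)S(=O)(=O)Cl
Why: Sulfonylation of an unhindered primary alcohol, any carboxylic–sulfonic mixed anhydride formed at the hindered C19 acid being hydrolysed back during the aqueous pyridine work-up.

Step 11
Reactants: 17 12-(p-tolylsulfonyloxy)-13,14,15,16-tetranorlabd-8(17)-en-19-oic acid; 18 lithium acetylide–ethylenediamine complex
Product: 19 15,16-dinorlabd-8(17)-en-13-yn-19-oic acid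
Conditions: 18 (excess), DMSO, rt; aq. NH4Cl, then dilute HCl
Reagents that add atoms: none
Why: SN2 alkylation of lithium acetylide by a primary tosylate in DMSO, which forms C12–C13; the first equivalent only makes the lithium carboxylate, and C12 is unbranched at its α- and β-carbons so elimination should be minor.

Step 12
Reactants: 19 15,16-dinorlabd-8(17)-en-13-yn-19-oic acid; 20 trimethylaluminium; 21 paraformaldehyde
Product: 24 isocupressic acid, via alkenylalane 22 (not isolated), via lithium alanate 23 (not isolated)
Conditions: Me3Al (4 equiv), Cp2ZrCl2 (0.3 equiv), CH2Cl2, 0 °C → rt; excess Me3Al removed in vacuo; n-BuLi, hexane–THF, −78 → 0 °C; (CH2O)n, THF, rt; 1 M HCl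
Reagents that add atoms: none
Why: Cp2ZrCl2 and Me3Al generate a methylzirconium–aluminium species that adds methyl and metal syn across C13≡C14, with the metal on terminal C14 and the methyl (C16) on C13, and transmetalation leaves the (E)-alkenyldimethylalane 22. n-Butyllithium turns 22 into the more nucleophilic alanate 23, whose alkenyl group adds to monomeric formaldehyde with retention to form C14–C15, so the 13E allylic alcohol follows from syn addition plus retention; no ring is closed and no stereocentre is created. The closest known reaction type is the zirconium-catalysed methylalumination of terminal alkynes with aldehyde capture (Negishi carboalumination), the standard entry to (E)-3-methylalk-2-en-1-ols. The step needs regioselectivity (metal to C14), which the terminal unbranched alkyne secures sterically, and chemoselectivity over C8=C17, which as an unactivated 1,1-disubstituted alkene should not be carbometalated by this achiral catalyst at room temperature. The C19 acid is taken up by the first equivalent of Me3Al as a hindered dimethylaluminium carboxylate, which should resist methylation at room temperature and is released on acidic work-up.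

Step 13
Reactants: 25 oleic acid
Product: 26 oleoyl chloride
Conditions: (COCl)2, DMF (cat.), CH2Cl2, 0 °C → rt; evaporate
Reagents that add atoms: oxalyl chloride, O=C(Cl)C(=O)Cl
Why: Acid chloride formation through the chloroiminium species from DMF and oxalyl chloride, under conditions mild enough to leave the Z-alkene unchanged.

Step 14
Reactants: 24 isocupressic acid; 26 oleoyl chloride
Product: 28 15-O-oleoylisocupressic acid (target), via mixed anhydride 27 (not isolated)
Conditions: 26 (2.2 equiv), pyridine, DMAP (cat.), CH2Cl2, 0 °C → rt; then THF–H2O–pyridine, rt; dilute HCl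
Reagents that add atoms: none
Why: DMAP-catalysed nucleophilic acyl substitution at the unhindered primary allylic alcohol; the C19 acid is carried along as a mixed anhydride that water and pyridine cleave at its unhindered oleoyl carbonyl, returning the free C19 acid.

**Compound list**

1 | podocarpic acid (12-hydroxypodocarpa-8,11,13-trien-19-oic acid) | Oc1ccc2CC[C@@H]3[C@](C)(CCC[C@]3(C)C(=O)O)c2c1 | starting material
2 | O-methylpodocarpic acid (12-methoxypodocarpa-8,11,13-trien-19-oic acid) | COc1ccc2CC[C@@H]3[C@](C)(CCC[C@]3(C)C(=O)O)c2c1 | intermediate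
3 | 12-methoxypodocarpa-8,12-dien-19-oic acid (Birch dienol ether) | COC1=CCC=2CC[C@@H]3[C@](C)(CCC[C@]3(C)C(=O)O)C=2C1 | intermediate
4 | 12-oxopodocarp-8-en-19-oic acid (deconjugated enone) | O=C1CCC=2CC[C@@H]3[C@](C)(CCC[C@]3(C)C(=O)O)C=2C1 | intermediate
5 | 12-oxopodocarp-9(11)-en-19-oic acid (8β-H) | O=C1CC[C@@H]2CC[C@@H]3[C@](C)(CCC[C@]3(C)C(=O)O)C2=C1 | intermediate
6 | 12-oxopodocarpan-19-oic acid (8β-H, 9α-H, trans–anti–trans) | O=C1CC[C@@H]2CC[C@@H]3[C@](C)(CCC[C@]3(C)C(=O)O)[C@H]2C1 | intermediate
7 | trimethylsilyl 12-(trimethylsilyloxy)podocarp-12-en-19-oate | C[Si](C)(C)OC1=CC[C@@H]2CC[C@@H]3[C@](C)(CCC[C@]3(C)C(=O)O[Si](C)(C)C)[C@H]2C1 | intermediate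
8 | 12-oxopodocarp-13-en-19-oic acid | O=C1C=C[C@@H]2CC[C@@H]3[C@](C)(CCC[C@]3(C)C(=O)O)[C@H]2C1 | intermediate
9 | 17-oxo-13,14,15,16-tetranorlabdane-12,19-dioic acid (8β-H; CHO on C8, CH2CO2H on C9; present largely as its cyclic pseudo-acid) | O=C[C@@H]1CC[C@@H]2[C@](C)(CCC[C@]2(C)C(=O)O)[C@H]1CC(=O)O | intermediate
10 | 17-hydroxy-13,14,15,16-tetranorlabdane-12,19-dioic acid (8β-H) | OC[C@@H]1CC[C@@H]2[C@](C)(CCC[C@]2(C)C(=O)O)[C@H]1CC(=O)O | intermediate
11 | 12-oxo-13-oxapodocarpan-19-oic acid (δ-lactone of 10 between C12 and the C14/C17 oxygen) | O=C1OC[C@@H]2CC[C@@H]3[C@](C)(CCC[C@]3(C)C(=O)O)[C@H]2C1 | intermediate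
12 | 17-(phenylselanyl)-13,14,15,16-tetranorlabdane-12,19-dioic acid (8β-H) | c1ccccc1[Se]C[C@@H]1CC[C@@H]2[C@](C)(CCC[C@]2(C)C(=O)O)[C@H]1CC(=O)O | intermediate
13 | 12-methyl hydrogen 17-(phenylselanyl)-13,14,15,16-tetranorlabdane-12,19-dioate (8β-H) | c1ccccc1[Se]C[C@@H]1CC[C@@H]2[C@](C)(CCC[C@]2(C)C(=O)O)[C@H]1CC(=O)OC | intermediate
14 | selenoxide of 13 (mixture at selenium) | O=[Se](C[C@@H]1CC[C@@H]2[C@](C)(CCC[C@]2(C)C(=O)O)[C@H]1CC(=O)OC)c1ccccc1 | intermediate
15 | 12-methyl hydrogen 13,14,15,16-tetranorlabd-8(17)-ene-12,19-dioate | C=C1CC[C@@H]2[C@](C)(CCC[C@]2(C)C(=O)O)[C@H]1CC(=O)OC | intermediate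
16 | 12-hydroxy-13,14,15,16-tetranorlabd-8(17)-en-19-oic acid | C=C1CC[C@@H]2[C@](C)(CCC[C@]2(C)C(=O)O)[C@H]1CCO | intermediate
17 | 12-(p-tolylsulfonyloxy)-13,14,15,16-tetranorlabd-8(17)-en-19-oic acid | C=C1CC[C@@H]2[C@](C)(CCC[C@]2(C)C(=O)O)[C@H]1CCOS(=O)(=O)c1ccc(C)cc1 | intermediate
18 | lithium acetylide–ethylenediamine complex | [Li+].[C-]#C.NCCN | starting material
19 | 15,16-dinorlabd-8(17)-en-13-yn-19-oic acid | C=C1CC[C@@H]2[C@](C)(CCC[C@]2(C)C(=O)O)[C@H]1CCC#C | intermediate
20 | trimethylaluminium | C[Al](C)C | starting material
21 | paraformaldehyde (monomer unit shown) | C=O | starting material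
22 | (13E)-14-(dimethylalumanyl)-15-norlabda-8(17),13-dien-19-oic acid dimethylaluminium carboxylate | C=C1CC[C@@H]2[C@](C)(CCC[C@]2(C)C(=O)O[Al](C)C)[C@H]1CC/C(C)=C/[Al](C)C | intermediate
23 | lithium butyl(dimethyl)alkenylalanate derived from 22 | [Li+].C=C1CC[C@@H]2[C@](C)(CCC[C@]2(C)C(=O)O[Al](C)C)[C@H]1CC/C(C)=C/[Al-](C)(C)CCCC | intermediate
24 | isocupressic acid ((13E)-15-hydroxylabda-8(17),13-dien-19-oic acid) | C=C1CC[C@@H]2[C@](C)(CCC[C@]2(C)C(=O)O)[C@H]1CC/C(C)=C/CO | intermediate
25 | oleic acid ((9Z)-octadec-9-enoic acid) | CCCCCCCC/C=C\CCCCCCCC(=O)O | starting material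
26 | oleoyl chloride | CCCCCCCC/C=C\CCCCCCCC(=O)Cl | intermediate
27 | 15-O-oleoylisocupressic oleic mixed anhydride | C=C1CC[C@@H]2[C@](C)(CCC[C@]2(C)C(=O)OC(=O)CCCCCCC/C=C\CCCCCCCC)[C@H]1CC/C(C)=C/COC(=O)CCCCCCC/C=C\CCCCCCCC | intermediate
28 | 15-O-oleoylisocupressic acid ((13E)-15-[(9Z)-octadec-9-enoyloxy]labda-8(17),13-dien-19-oic acid) | C=C1CC[C@@H]2[C@](C)(CCC[C@]2(C)C(=O)O)[C@H]1CC/C(C)=C/COC(=O)CCCCCCC/C=C\CCCCCCCC | target

**Step count**

Total: 14 steps. Longest linear sequence: 13 steps (steps 1–12 and 14, from podocarpic acid); step 13 is a one-step side branch.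

**Steps most likely to fail**

Step 12 (key step). The aluminium carboxylate may tie up the zirconium catalyst so that carbometalation stalls, or the alanate may be protonated instead of hydroxymethylated, losing the metal before C14–C15 is formed. Fallback, from 19 back to 24: the alkyne is hydrated with Markovnikov selectivity under gold(I) catalysis (IPrAuCl/AgSbF6, aqueous dioxane) to the methyl ketone 13-oxo-14,15-dinorlabd-8(17)-en-19-oic acid F1, the alkyne CH becoming C16. Horner–Wadsworth–Emmons reaction with triethyl phosphonoacetate (NaH, THF, carboxylate preformed) should give the 15-ethyl hydrogen (13E)-labda-8(17),13-diene-15,19-dioate F2, with the E isomer expected to predominate and the Z isomer to be removed by chromatography. DIBAL-H (CH2Cl2, −78 °C) then reduces the conjugated ester to the allylic alcohol 24.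

Step 4. Enolisation may not discriminate well enough between C13 and C11, or dehydrogenation may run on to a dienone. Fallback, from 6 back to 8: the ketone is brominated through its acid-generated, thermodynamically preferred Δ12 enol with phenyltrimethylammonium tribromide in THF to 13α-bromo-12-oxopodocarpan-19-oic acid F3, and dehydrobromination with Li2CO3/LiBr in DMF at 120 °C gives enone 8.

Step 6. SN2 attack at the β-branched O–CH2 carbon may be too slow, leaving the lactone unchanged while the selenolate is lost to oxidation; the elimination of the primary phenyl selenoxide in step 8 is a related weak point. Fallback, from 11 back to 15: the lactone is opened under acid activation with HBr in acetic acid followed by methanol, which should give in one flask the 12-methyl hydrogen 17-bromo-13,14,15,16-tetranorlabdane-12,19-dioate F4 (bromide opens the protonated lactone and the freed C12 acid is esterified). E2 elimination with KOt-Bu in THF then delivers alkene 15, bypassing 12–14.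

**Further compounds**

F1 | step 12 | 13-oxo-14,15-dinorlabd-8(17)-en-19-oic acid | C=C1CC[C@@H]2[C@](C)(CCC[C@]2(C)C(=O)O)[C@H]1CCC(C)=O
F2 | step 12 | 15-ethyl hydrogen (13E)-labda-8(17),13-diene-15,19-dioate | C=C1CC[C@@H]2[C@](C)(CCC[C@]2(C)C(=O)O)[C@H]1CC/C(C)=C/C(=O)OCC
F3 | step 4 | 13α-bromo-12-oxopodocarpan-19-oic acid | O=C1[C@H](Br)C[C@@H]2CC[C@@H]3[C@](C)(CCC[C@]3(C)C(=O)O)[C@H]2C1
F4 | step 6 | 12-methyl hydrogen 17-bromo-13,14,15,16-tetranorlabdane-12,19-dioate (8β-H) | BrC[C@@H]1CC[C@@H]2[C@](C)(CCC[C@]2(C)C(=O)O)[C@H]1CC(=O)OC
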